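**Late plateau.** At late times the epsilon flask has no substrate to speak of, reading 0% at 15.0 min, and its target from 8.00 min on averages 6.80%, each reading scattered by 2 percentage points. Taking that plateau as the share that passed through intermediate A, nearly all of the substrate went to side product.

| setting | beta | epsilon | noon | winter | dawn | summer |
|---|---|---|---|---|---|---|
| substrate | 0.050 M | 0.050 M | 0.050 M | 0.050 M | 0.050 M | 0.050 M |
| coupling partner | 0.030 M | 0.030 M | 0.0300 M | 0.0300 M | 0.0300 M | 0.0300 M |
| second reagent | 0.060 M | 2.4 M | 0.0500 M | 0.150 M | 0.500 M | 1.50 M |
| third reagent | 0.075 M | 0.075 M | 0.0750 M | 0.0750 M | 0.0750 M | 0.0750 M |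
| capture agent | 1 mM | 1 mM | 1.00 mM | 1.00 mM | 1.00 mM | 1.00 mM |
| remark | run made earlier | run made earlier |  |  |  |  |
| time |  |  | 50 min | 50 min | 50 min | 50 min |

| run | time / min | target / % | substrate / % |
|---|---|---|---|
| beta | 1.33 | 0 | 27 |
| beta | 4.00 | 7 | 6 |
| beta | 8.00 | 6 | 6 |
| beta | 10.0 | 9 | 3 |
| beta | 15.0 | 18 | 0 |
| beta | 20.0 | 24 | 0 |
| beta | 25.0 | 31 | 0 |
| epsilon | 1.33 | 3 | 2 |
| epsilon | 4.00 | 4 | 1 |
| epsilon | 8.00 | 6 | 0 |
| epsilon | 10.0 | 6 | 2 |
| epsilon | 15.0 | 5 | 0 |
| epsilon | 20.0 | 6 | 1 |
| epsilon | 25.0 | 11 | 3 |

(readings scatter by 2 percentage points)

- reactions considered so far: substrate + coupling partner -> intermediate A; second reagent + intermediate A -> intermediate B; third reagent + intermediate B -> target; substrate + second reagent -> side product; intermediate B + capture agent -> trapped intermediate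
- "hardly changes" means that all values lie within two and a half points (for a concentration: within two and a half percent of the largest)

- amount of target at the end, in percent of the substrate charged for noon, winter, dawn, summer, in this order
- the shape of the row from first to last (falls all the way / falls, then rises / hardly changes / rises all the way / rises, then falls)

**Fractions left.** Coupling partner and second reagent both consume the same substrate, each in proportion to its own level. Their fractions left, b and d, therefore decay on one shared clock, the time integral of substrate, however that substrate moves. The ratio S = ln b / ln d, the selectivity factor, says how much faster coupling partner decays on that clock, and b = d^S. Here d counts second reagent lost to side product. In epsilon the plateau gives b = 88.7% and d = 98.1%, so S reads 6.13.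

**First doubt.** Some intermediate B may have gone to capture agent, whose charge equals 2.00% of the substrate. Adding that whole charge to the plateau gives b = 85.3% and d = 98.1%, so S reads 8.27. The reading is therefore a bracket, not one value, and both ends carry the scatter of the readings.

**Summer estimate.** In summer, side product can use at most 3.33% of the second reagent, so d stays near one and the start share of substrate entering intermediate A is S times the coupling partner level, divided by that product plus the second reagent level. That gives 10.9% to 14.2%. But coupling partner falls meanwhile. Using its mean level, the share becomes 10.0% to 12.7%, and that bracket is my own estimate for summer's target.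

**Second doubt.** The rule counts entry into intermediate A, not arrival at target. In beta, target readings still climb from 18% to 31% between 15.0 min and 25.0 min, so the flasks low in second reagent need a time argument as well.

**The forecast.** It gives 32%, 43%, 23% and 9%, a row that rises, then falls. For the first point it argues that “the A + second reagent step is slow and second order”. Its last point, 9%, stands below my bracket.

**The flask.** The row is 38.1%, 44.2%, 25.1% and 11.4%, so it rises, then falls. Summer lies inside the bracket, and noon still holds 16.5% as intermediate A at 50.0 min.

    substrate + coupling partner → intermediate A (k = 0.841 M⁻¹ s⁻¹)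
    second reagent + intermediate A → intermediate B (k = 0.0286 M⁻¹ s⁻¹)
    third reagent + intermediate B → target (k = 0.0258 M⁻¹ s⁻¹)
    substrate + second reagent → side product (k = 0.115 M⁻¹ s⁻¹)
    intermediate B + capture agent → trapped intermediate (k = 0.0515 M⁻¹ s⁻¹)

**Winter check.** Winter's side product, 53.8%, means d = 82.1%, counting as before only second reagent lost to side product. Raised to the two readings of S, this puts coupling partner left between 19.5% and 29.7%. Winter's flask holds 23%.

All runs were computed with made-up constants; scatter was added.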